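## Retrosynthetic overview

1. Andrographolide ⇐ its 3,19-acetonide **22** ⇐ a single Ni-catalysed alkylative cyclisation that joins the C11 zinc reagent from decalin iodide **17** with 2-oxoethyl propiolate **21**. This forms C11–C12, C13–C14, the E-alkene and the lactone ring (last ring formed).
2. Decalin **17** ⇐ epoxide-initiated, allylsilane-terminated cationic bicyclisation of polyene **14**. Rings A and B form together, with C4, C5, C9, C10 and the 8(17)-methylene set in this step.
3. Polyene **14** ⇐ B-alkyl Suzuki coupling (C5–C6) of epoxy vinyl iodide **7** (head) with silyl diene **13** (tail).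
4. Head **7** ⇐ pent-4-yn-1-ol (Zr-catalysed carboalumination, Still–Gennari, Sharpless epoxidation sets absolute configuration). Tail **13** ⇐ propargyl alcohol + vinyl bromide (Sonogashira, Red-Al/I2, Kumada).
5. Ring order: A and B together (cationic cascade), then the butyrolactone (Ni).

Assumptions: in-situ reagent generation (9-BBN hydroboration, zinc insertion) is counted within the coupling step it serves; the olefination phosphonate and organometallic reagents are treated as reagents. Atom numbering in the text is labdane numbering (C17 = exocyclic CH2, C18 = 4-Me, C19 = 4-CH2O, C20 = 10-Me, C11 = CH2 on C9).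

## Route

**Step 1**
Reactants: **1** pent-4-yn-1-ol
Product: **2** (E)-5-iodo-4-methylpent-4-en-1-ol
Conditions: Me3Al (3 equiv), Cp2ZrCl2 (0.25 equiv), CH2Cl2, 0 °C→rt; then I2, THF, −30→0 °C
Reagents that add atoms: trimethylaluminium, C[Al](C)C; iodine, II
Why: Zr-catalysed carboalumination (Negishi) adds Me and Al syn with Me on the internal carbon, and iodinolysis with retention gives the E-vinyl iodide (future C5=C10 geometry).

**Step 2**
Reactants: **2**
Product: **3** (E)-5-iodo-4-methylpent-4-enal
Conditions: Dess–Martin periodinane, NaHCO3, CH2Cl2, 0 °C→rt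
Reagents that add atoms: none
Why: Dess–Martin oxidation of a primary alcohol; the vinyl iodide is inert.

**Step 3**
Reactants: **3**
Product: **4** methyl (2Z,6E)-7-iodo-2,6-dimethylhepta-2,6-dienoate
Conditions: (CF3CH2O)2P(O)CH(CH3)CO2Me, KHMDS, 18-crown-6, THF, −78 °C
Reagents that add atoms: methyl 2-[bis(2,2,2-trifluoroethoxy)phosphoryl]propanoate, COC(=O)C(C)P(=O)(OCC(F)(F)F)OCC(F)(F)F
Why: Still–Gennari olefination is kinetically Z-selective, placing the ester carbon (future C19) cis to the chain.

**Step 4**
Reactants: **4**
Product: **5** (2Z,6E)-7-iodo-2,6-dimethylhepta-2,6-dien-1-ol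
Conditions: DIBAL-H (2.5 equiv), CH2Cl2, −78 °C
Reagents that add atoms: none
Why: DIBAL 1,2-reduction of the enoate leaves both alkene geometries and the vinyl iodide untouched.

**Step 5**
Reactants: **5**
Product: **6** [(2S,3R)-3-[(3E)-4-iodo-3-methylbut-3-en-1-yl]-2-methyloxiran-2-yl]methanol
Conditions: Ti(OiPr)4, L-(+)-diethyl tartrate, t-BuOOH, 4 Å MS, CH2Cl2, −20 °C
Reagents that add atoms: tert-butyl hydroperoxide, CC(C)(C)OO
Why: Sharpless asymmetric epoxidation is directed by the allylic OH only, and L-(+)-tartrate gives the (2S,3R)-epoxide. This fixes C3 and, after inversion in step 12, C4.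

**Step 6**
Reactants: **6**
Product: **7** triethyl{[(2S,3R)-3-[(3E)-4-iodo-3-methylbut-3-en-1-yl]-2-methyloxiran-2-yl]methoxy}silane
Conditions: TESCl, imidazole, CH2Cl2, 0 °C
Reagents that add atoms: chlorotriethylsilane, CC[Si](Cl)(CC)CC
Why: Mild silylation of the primary epoxy alcohol avoids Payne rearrangement.

**Step 7**
Reactants: **8** prop-2-yn-1-ol; **9** vinyl bromide
Product: **10** pent-4-en-2-yn-1-ol
Conditions: PdCl2(PPh3)2 (2 mol%), CuI (4 mol%), iPr2NH, THF, 0 °C→rt
Reagents that add atoms: none
Why: Sonogashira coupling of a terminal alkyne with a vinyl halide.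

**Step 8**
Reactants: **10**
Product: **11** (2Z)-3-iodopenta-2,4-dien-1-ol
Conditions: Red-Al, THF, 0 °C→rt; then I2, THF, −78→0 °C
Reagents that add atoms: iodine, II
Why: Hydroxyl-directed trans-hydroalumination puts Al on C3 cis to the CH2O arm, and iodinolysis with retention gives the Z-iodide.

**Step 9**
Reactants: **11**
Product: **12** (2Z)-3-[(trimethylsilyl)methyl]penta-2,4-dien-1-ol
Conditions: Me3SiCH2MgCl (3 equiv), Pd(PPh3)4 (5 mol%), THF, 0 °C→rt
Reagents that add atoms: (trimethylsilyl)methylmagnesium chloride, C[Si](C)(C)C[Mg]Cl
Why: Kumada–Corriu coupling with retention places CH2SiMe3 cis to the CH2O arm and the vinyl group trans to it, the geometry that later gives an equatorial C9 substituent.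

**Step 10**
Reactants: **12**
Product: **13** triethyl{[(2Z)-3-[(trimethylsilyl)methyl]penta-2,4-dien-1-yl]oxy}silane
Conditions: TESCl, imidazole, CH2Cl2, 0 °C
Reagents that add atoms: chlorotriethylsilane, CC[Si](Cl)(CC)CC
Why: Standard silylation; neutral conditions keep the acid-sensitive allylsilane intact.

**Step 11**
Reactants: **13**; **7**
Product: **14** triethyl{[(2S,3R)-2-methyl-3-[(3E,7Z)-3-methyl-9-[(triethylsilyl)oxy]-7-[(trimethylsilyl)methyl]nona-3,7-dien-1-yl]oxiran-2-yl]methoxy}silane
Conditions: **13**, 9-BBN, THF, 0 °C→rt; then **7**, PdCl2(dppf) (5 mol%), AsPh3, Cs2CO3, DMF/H2O, rt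
Reagents that add atoms: none (9-BBN delivers H only)
Why: B-alkyl Suzuki–Miyaura coupling: 9-BBN adds anti-Markovnikov to the monosubstituted vinyl of the diene, and Pd coupling with the vinyl iodide retains the E geometry. The epoxide, silyl ethers and allylsilane tolerate the mild base.

**Step 12**
Reactants: **14**
Product: **15** trans-decalin with ring stereocentres as in andrographolide: 3-OH (3R, equatorial), 4-CH2OTES axial and cis to the 10-Me, 5-H trans to 10-Me, 9-CH2OTES equatorial, 8(17)-exocyclic methylene
Conditions: MeAlCl2 (1.2 equiv), CH2Cl2, −78 °C; Et3N/MeOH quench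
Reagents that add atoms: none
Why: Epoxide-initiated cationic polyene cyclisation through a chair–chair (Stork–Eschenmoser) transition state. Anti opening at the tertiary epoxide carbon inverts C4 (the Z-CH2O arm becomes axial) and keeps C3–O equatorial. The E-alkene gives the trans ring fusion, and the allylsilane gives the equatorial C9 arm and only the exocyclic alkene on loss of Me3Si+.

**Step 13**
Reactants: **15**
Product: **16** 3,19-O-isopropylidene acetonide of the decalin triol, with free C11–OH
Conditions: CSA (10 mol%), 2,2-dimethoxypropane, acetone/MeOH (20:1), rt; aq. NaHCO3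
Reagents that add atoms: 2,2-dimethoxypropane, COC(C)(C)OC
Why: Acid-catalysed desilylation and transketalisation in one pot; only the cis 1,3-diol (O3/O19) can close a six-membered acetonide, so C11–OH stays free.

**Step 14**
Reactants: **16**
Product: **17** the corresponding C11 iodide (3,19-acetonide retained)
Conditions: I2, PPh3, imidazole, toluene, 60 °C
Reagents that add atoms: iodine, II
Why: Appel-type (Garegg–Samuelsson) iodination by SN2 at the primary carbon; the imidazole buffer protects the acetonide and the exocyclic alkene.

**Step 15**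
Reactants: **18** propiolic acid; **19** ethylene glycol (5 equiv)
Product: **20** 2-hydroxyethyl prop-2-ynoate
Conditions: DCC, DMAP (5 mol%), CH2Cl2/THF, −20→0 °C
Reagents that add atoms: none
Why: Steglich esterification; excess diol gives the mono-ester, and low temperature limits amine addition to the ynoate.

**Step 16**
Reactants: **20**
Product: **21** 2-oxoethyl prop-2-ynoate
Conditions: Dess–Martin periodinane, NaHCO3, CH2Cl2, 0 °C; filtered and used at once
Reagents that add atoms: none
Why: Dess–Martin oxidation under neutral conditions gives the sensitive α-acyloxy aldehyde without touching the ynoate.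

**Step 17**
Reactants: **17**; **21** (1.5 equiv)
Product: **22** 3,19-O-isopropylidene andrographolide (12E, 14S)
Conditions: **17**, activated Zn dust, LiCl, THF, 40 °C (gives RZnI·LiCl); then Ni(cod)2 (10 mol%), chiral spiro-phosphoramidite (SIPHOS-PE type, 12 mol%; antipode chosen by screening to give 14S), THF, 0 °C, **21** added by syringe pump
Reagents that add atoms: none
Why: Proposed new method: Ni(0) binds the alkyne and the tethered aldehyde of **21** and undergoes oxidative cyclisation to an oxanickelacyclopentene, with the chiral ligand setting C14. Only the 5-exo mode is geometrically possible, and the slim propiolate keeps the s-cis ester rotamer accessible. Transmetalation of the C11 alkylzinc to Ni–O and C(sp3)–C(sp2) reductive elimination then put C11 on C12 cis to C14, which is the E-alkylidene, and release Ni(0). A π-acidic monodentate ligand is chosen to favour reductive elimination over β-H elimination from the hindered β-branched alkyl. The closest known reaction types are Ni(0)-catalysed alkylative cyclisation of carbon-tethered ynals with organozincs (racemic) and Ni/phosphoramidite enantioselective alkylative alkyne–aldehyde coupling with Me2Zn. New here are the ynoate–aldehyde ester tether, a complex β-H-bearing alkylzinc, and enantiocontrol in the cyclisation. Any 14-epimer is a separable diastereomer.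

**Step 18**
Reactants: **22**
Product: **23** andrographolide
Conditions: AcOH/H2O (7:3), rt
Reagents that add atoms: none
Why: Mild acid hydrolysis of the acetonide; the allylic 14-OH, the E-alkylidene lactone and the exocyclic alkene survive, and no stereocentre is touched.

## Compound list

1 | pent-4-yn-1-ol | C#CCCCO | starting material
2 | (E)-5-iodo-4-methylpent-4-en-1-ol | OCCC/C(C)=C/I | intermediate
3 | (E)-5-iodo-4-methylpent-4-enal | O=CCC/C(C)=C/I | intermediate
4 | methyl (2Z,6E)-7-iodo-2,6-dimethylhepta-2,6-dienoate | COC(=O)/C(C)=C\CC/C(C)=C/I | intermediate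
5 | (2Z,6E)-7-iodo-2,6-dimethylhepta-2,6-dien-1-ol | OC/C(C)=C\CC/C(C)=C/I | intermediate
6 | [(2S,3R)-3-[(3E)-4-iodo-3-methylbut-3-en-1-yl]-2-methyloxiran-2-yl]methanol | C[C@@]1(CO)O[C@@H]1CC/C(C)=C/I | intermediate
7 | TES ether of 6 | C[C@@]1(CO[Si](CC)(CC)CC)O[C@@H]1CC/C(C)=C/I | intermediate
8 | prop-2-yn-1-ol | C#CCO | starting material
9 | vinyl bromide | C=CBr | starting material
10 | pent-4-en-2-yn-1-ol | C=CC#CCO | intermediate
11 | (2Z)-3-iodopenta-2,4-dien-1-ol | OC/C=C(\I)C=C | intermediate
12 | (2Z)-3-[(trimethylsilyl)methyl]penta-2,4-dien-1-ol | OC/C=C(\C[Si](C)(C)C)C=C | intermediate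
13 | TES ether of 12 | CC[Si](CC)(CC)OC/C=C(\C[Si](C)(C)C)C=C | intermediate
14 | epoxy-diene allylsilane (cyclisation precursor) | C[C@@]1(CO[Si](CC)(CC)CC)O[C@@H]1CC/C(C)=C/CC/C(C[Si](C)(C)C)=C/CO[Si](CC)(CC)CC | intermediate
15 | 3-hydroxy-11,19-bis(triethylsilyloxy) 8(17)-methylene decalin (andrographolide A/B core) | C=C1CC[C@@H]2[C@](C)(CO[Si](CC)(CC)CC)[C@H](O)CC[C@@]2(C)[C@@H]1CO[Si](CC)(CC)CC | intermediate
16 | 3,19-acetonide, C11 alcohol | C=C1CC[C@@H]2[C@]3(C)COC(C)(C)O[C@@H]3CC[C@@]2(C)[C@@H]1CO | intermediate
17 | 3,19-acetonide, C11 iodide | C=C1CC[C@@H]2[C@]3(C)COC(C)(C)O[C@@H]3CC[C@@]2(C)[C@@H]1CI | intermediate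
18 | propiolic acid | C#CC(=O)O | starting material
19 | ethylene glycol | OCCO | starting material
20 | 2-hydroxyethyl prop-2-ynoate | C#CC(=O)OCCO | intermediate
21 | 2-oxoethyl prop-2-ynoate | C#CC(=O)OCC=O | intermediate
22 | 3,19-O-isopropylidene andrographolide | C=C1CC[C@@H]2[C@]3(C)COC(C)(C)O[C@@H]3CC[C@@]2(C)[C@@H]1C/C=C1/C(=O)OC[C@H]1O | intermediate
23 | andrographolide | C=C1CC[C@@H]2[C@](C)(CO)[C@H](O)CC[C@@]2(C)[C@@H]1C/C=C1/C(=O)OC[C@H]1O | target

## Step count and risks

Total steps: 18. Longest linear sequence: 12 (steps 1–6, 11–14, 17, 18), which is exactly two thirds of the total.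

Steps most likely to fail:

1. **Step 17 (the proposed new Ni alkylative cyclisation).** Risks are β-H elimination giving the reduced methylene lactone, poor control at C14, and ynoate oligomerisation. Fallback with known chemistry: convert **16** to the C11 triflate and displace it with the lithium acetylide of (S)-4-ethynyl-2,2-dimethyl-1,3-dioxolane. Then remove the acetonides and close the lactone by Pd-catalysed cyclocarbonylation of the homopropargylic diol under CO. Syn H/CO addition gives the E-alkylidene, and C14 comes from the preformed stereocentre.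

2. **Step 12 (cationic bicyclisation).** Risks are epoxide-to-ketone rearrangement, monocyclisation, protodesilylation, and ionisation of the allylic silyl ether. Fallback: replace the allylsilane terminator with a β-keto ester terminator. The polyene is made by alkylating the methyl acetoacetate dianion with the corresponding epoxy allylic bromide and cyclised with SnCl4 to the 8-oxo-9-carbomethoxy decalin. Lombardo methylenation and ester reduction then give the same C11 alcohol.

3. **Step 11 (diene hydroboration / B-alkyl Suzuki).** Risks are non-selective or double hydroboration of the 2-substituted diene. Fallback: Negishi C(sp3)–C(sp2) coupling of **7** with the homoallylic zinc reagent IZnCH2CH2C(CH2SiMe3)=CHCH2OTES. This is made from but-3-yn-1-ol by hydroxymethylation, Red-Al/I2, Kumada coupling and Appel iodination, so no diene hydroboration is needed.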